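The constants belong to no real substance; no experiment stands behind them.

Two sums stay constant in these flasks: X plus X.G plus free J plus D stays at the charge of X, and G plus X.G stays at the charge of catalyst.

| flask | X | G | time |
|---|---|---|---|
| larch | 2.6 M | 1.0 mM | 5.0 h |
| alder | 2.6 M | 1.5 mM | 5.0 h |
| birch | 2.6 M | 2.5 mM | 5.0 h |
| cedar | 2.6 M | 4.0 mM | 5.0 h |
| maple | 2.6 M | 5.0 mM | 5.0 h |

    X + G → X.G (k1 = 3.1 M⁻¹ s⁻¹)
    X.G → G + J (k2 = 0.20 s⁻¹)
    D ⇌ J, rate k3*(cs3 - [J]) while solid is left; crystals form when [J] > cs3 (cs3 = 0.83 M, k3 = 0.042 s⁻¹)

- what is said of J includes D
- D is a solid; its amount is given per volume of the solution
- the concentration of J that is asked is that of its free form alone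
- "hardly changes" means that all values lie within two and a half points (for a concentration: within two and a half percent of the largest)
- run time (larch): 5.0 h

1. [J] (only what is free in solution) at the end for larch, alder, birch, cedar, maple, in this order
2. the shape of the row from first to last (rises, then falls / rises all the way / falls, then rises / hardly changes / falls all the way)

I build up larch, whose catalyst charge is the smallest of the row, one process at a time. First I take the release step by itself and suppose that the whole catalyst stands as X.G. Then J appears at the release constant times the catalyst charge, 0.200 mM s⁻¹, whatever X is, and the charge of X lasts 3.61 h.

Next I add the binding step. Its balance with release gives a concentration, the ratio of the two constants, 0.0645 M, the Michaelis constant. The bound share of the catalyst is X over X plus this constant, which is 97.6 % at the charge, so X.G is the resting state and release the rate-limiting step. I solve the two ends and join them. Far above that constant the rate is zero order in X, and far below it first order, and integrating the whole curve simply adds the two times. The low end adds 0.350 h. The sum for larch is 3.89 h. This is the clearing time, the time that brings X under 2.00 % of its charge, and it varies inversely with the catalyst charge.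

Last I add the crystals. D stands on neither side of the first two steps, so the clearing time stays as it was. The charge of X exceeds the solubility by 1.77 M, and in larch the solubility is passed after about 1.15 h. Any gap between free J and the solubility closes within about 23.8 s, far shorter than the clearing time, which itself is shorter than the run. So I commit to 0.830 M for larch, 0.830 M for alder, 0.830 M for birch, 0.830 M for cedar and 0.830 M for maple, a row that hardly changes.

The forecast gives 0.83 M, 0.83 M, 0.83 M, 0.83 M and 0.83 M, a row that hardly changes, since “free J sits at the solubility limit with solid present”.

The simulation gives 0.830 M, 0.830 M, 0.830 M, 0.830 M and 0.830 M, a row that hardly changes.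

In larch, X falls under 2.00 % of its charge at a reading of 3.89 h, beside a clearing time of 3.89 h and a run of 5.0 h, and after 5.00 h D holds 68.1 % of the X charged. Maple's clearing time is 0.778 h, shorter than 1.50 h, and at that time G makes up 100 % of maple's catalyst.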